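**Retrosynthetic overview**
1. Feature. Each quinone is numbered C1(=O), C2(OH), C3(Me), C4(=O), C5 (biaryl carbon), C6 (chain carbon). Ring A bears the 2-methoxyphenethyl chain and ring B (primed) the phenethyl chain. In ring A, the ring B aryl on C5 and the chain carbon Cα on C6 are vicinal, and the other neighbour of C6 is the C1 oxygen. A 3-alkoxyaryne C5≡C6 leaves exactly this pattern when it takes a carbon nucleophile at C5 and a carbon electrophile at C6.
2. 33 ⇒ bis(methoxyquinone) 32 (two vinylogous esters) ⇒ phenol 30 (ring A quinone by para-oxidation of the C1 phenol at C4–H; ring B quinone by oxidative demethylation at C1'/C4') ⇒ aldehyde 26 (Cα=Cβ Wittig reaction, hydrogenation, release of the C1 phenol beside the formyl group).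
3. 26 ⇒ iodo triflate 8 + arylmagnesium bromide 19 + DMF 22. C5–C5' and C6–Cα form in one flask, and C4 stays C–H so that only the C1 oxygen flanks the aryne.
4. 8 comes from 2,3-dimethoxytoluene (C–H borylation/oxidation, MOM-directed lithiation/iodination, triflation). 19 comes from 2,4-dimethoxy-3-methylbenzaldehyde (Baeyer–Villiger oxidation, phenol-directed ortho-formylation, Wittig/H2, bromination last, Mg insertion).
5. No ring is built. All four six-membered rings are bought as arenes, and the quinones are unveiled at the end, ring A (step 18) before ring B (step 19).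

Key step: step 14

Assumption: the SMILES gives no descriptor for the hindered C5–C5' axis and the molecule has no stereocentre, so the axis is left uncontrolled (racemic material).

**Step 1**
Reactants: 1 2,3-dimethoxytoluene
Product: 3 3,4-dimethoxy-5-methylphenol, via aryl pinacolboronate 2 (not isolated)
Conditions: [Ir(OMe)(cod)]2 (1.5 mol%), 4,4'-di-tert-butyl-2,2'-bipyridine (3 mol%), B2pin2, THF, 80 °C; then 30% H2O2, aq NaOH, 0 °C to rt
Reagents that add atoms: bis(pinacolato)diboron, CC1(C)OB(OC1(C)C)B1OC(C)(C)C(C)(C)O1 (boryl group of 2); hydrogen peroxide, OO (phenol oxygen of 3)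
Why: Iridium-catalysed aromatic C–H borylation is sterically governed and in a 1,2,3-trisubstituted arene reaches the one C–H without an ortho neighbour (future C5), and the boronate is oxidised in the same flask without change of position (borylation–oxidation sequence).

**Step 2**
Reactants: 3 3,4-dimethoxy-5-methylphenol
Product: 4 1,2-dimethoxy-5-(methoxymethoxy)-3-methylbenzene
Conditions: MOMCl, iPr2NEt, CH2Cl2, 0 °C to rt
Reagents that add atoms: chloromethyl methyl ether, COCCl
Why: O-alkylation of the phenol (Williamson type) installs an acetal that protects the C5 oxygen and also directs the coming lithiation.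

**Step 3**
Reactants: 4 1,2-dimethoxy-5-(methoxymethoxy)-3-methylbenzene
Product: 6 2-iodo-3,4-dimethoxy-1-(methoxymethoxy)-5-methylbenzene, via aryllithium 5 (not isolated)
Conditions: n-BuLi, THF, 0 °C; then I2, −78 °C to rt; aq Na2S2O3
Reagents that add atoms: n-butyllithium, [Li]CCCC (lithium of 5); iodine, II
Why: In this directed ortho-metalation the C6–H lies between the OMOM group and the C1 methoxy group, so two coordinating oxygens cooperate and this proton is removed rather than the C4–H beside the methyl group, a choice that electrophilic iodination of the free phenol would not make reliably.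

**Step 4**
Reactants: 6 2-iodo-3,4-dimethoxy-1-(methoxymethoxy)-5-methylbenzene
Product: 7 2-iodo-3,4-dimethoxy-5-methylphenol
Conditions: conc. HCl (cat.), MeOH, 45 °C
Reagents that add atoms: none
Why: Acid-catalysed acetal exchange with methanol removes the MOM group under conditions that leave the aryl methyl ethers and the aryl iodide untouched.

**Step 5**
Reactants: 7 2-iodo-3,4-dimethoxy-5-methylphenol
Product: 8 2-iodo-3,4-dimethoxy-5-methylphenyl trifluoromethanesulfonate
Conditions: Tf2O, pyridine, CH2Cl2, 0 °C
Reagents that add atoms: trifluoromethanesulfonic anhydride, O=S(=O)(OS(=O)(=O)C(F)(F)F)C(F)(F)F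
Why: Routine O-sulfonylation of a phenol places the leaving group for the later 1,2-elimination on C5 next to the C6 iodine.

**Step 6**
Reactants: 9 2,4-dimethoxy-3-methylbenzaldehyde
Product: 11 2,4-dimethoxy-3-methylphenol, via aryl formate 10 (not isolated)
Conditions: mCPBA, CH2Cl2, 0 °C to rt; then KOH, MeOH–H2O, 0 °C; HCl
Reagents that add atoms: 3-chloroperoxybenzoic acid, O=C(OO)c1cccc(Cl)c1
Why: In this Baeyer–Villiger (Dakin-type) oxidation the electron-rich aryl group migrates in preference to hydride, and saponification of the formate frees the phenol that becomes the C1' oxygen.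

**Step 7**
Reactants: 11 2,4-dimethoxy-3-methylphenol
Product: 12 2-hydroxy-3,5-dimethoxy-4-methylbenzaldehyde
Conditions: MgCl2 (anhydrous), Et3N, (CH2O)n, MeCN, reflux; 1 M HCl
Reagents that add atoms: paraformaldehyde (as formaldehyde), C=O
Why: In the Casnati–Skattebøl formylation the magnesium phenoxide delivers formaldehyde through a six-membered chelate only to the ortho carbon, C6' is the single free ortho site so the intrinsically more nucleophilic C5' is bypassed, and a second formaldehyde oxidises the benzylic alkoxide by hydride transfer.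

**Step 8**
Reactants: 12 2-hydroxy-3,5-dimethoxy-4-methylbenzaldehyde
Product: 13 2,3,5-trimethoxy-4-methylbenzaldehyde
Conditions: MeI, K2CO3, acetone, reflux
Reagents that add atoms: iodomethane, CI
Why: Williamson methylation of the phenoxide caps the C1' oxygen so that ring B carries the para pair of methyl ethers (C1'/C4') needed for the final oxidative demethylation.

**Step 9**
Reactants: 13 2,3,5-trimethoxy-4-methylbenzaldehyde; 14 benzyltriphenylphosphonium chloride
Product: 16 1,3,4-trimethoxy-2-methyl-5-(2-phenylethenyl)benzene (E/Z mixture), via benzylidene ylide 15 (not isolated)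
Conditions: KOtBu, THF, 0 °C; then 13, 0 °C to rt
Reagents that add atoms: none
Why: A Wittig olefination with a semi-stabilised ylide on an aldehyde with only one ortho substituent is reliable, and the alkene geometry does not matter because the double bond is saturated next.

**Step 10**
Reactants: 16 1,3,4-trimethoxy-2-methyl-5-(2-phenylethenyl)benzene
Product: 17 1,3,4-trimethoxy-2-methyl-5-(2-phenylethyl)benzene
Conditions: H2 (1 bar), 10% Pd/C, EtOAc, rt
Reagents that add atoms: none
Why: Heterogeneous catalytic hydrogenation saturates both stilbene isomers to the same bibenzyl, and it is run before any halogen is present.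

**Step 11**
Reactants: 17 1,3,4-trimethoxy-2-methyl-5-(2-phenylethyl)benzene
Product: 18 1-bromo-2,4,5-trimethoxy-3-methyl-6-(2-phenylethyl)benzene
Conditions: NBS, MeCN, 0 °C to rt, dark
Reagents that add atoms: N-bromosuccinimide, O=C1CCC(=O)N1Br
Why: Electrophilic aromatic bromination can only strike C5', the last C–H of the trimethoxy ring (ortho to the C4' and para to the C2' methoxy group), while the plain phenyl ring is far less reactive and the polar medium in the dark disfavours benzylic radical bromination.

**Step 12**
Reactants: 18 1-bromo-2,4,5-trimethoxy-3-methyl-6-(2-phenylethyl)benzene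
Product: 19 [2,4,5-trimethoxy-3-methyl-6-(2-phenylethyl)phenyl]magnesium bromide (used as a titrated THF solution)
Conditions: Mg turnings, LiCl, BrCH2CH2Br (5 mol%), THF, 25 to 50 °C
Reagents that add atoms: magnesium, [Mg]
Why: Grignard formation by direct insertion is established for fully substituted polymethoxyaryl bromides, and LiCl keeps the metal surface clean and the hindered reagent in solution.

**Step 13**
Reactants: 20 2-methoxybenzyl chloride
Product: 21 (2-methoxybenzyl)triphenylphosphonium chloride
Conditions: PPh3, toluene, reflux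
Reagents that add atoms: triphenylphosphine, c1ccc(cc1)P(c1ccccc1)c1ccccc1
Why: SN2 quaternisation of triphenylphosphine by a reactive benzylic chloride gives the salt, which precipitates from toluene.

**Step 14**
Reactants: 8 2-iodo-3,4-dimethoxy-5-methylphenyl trifluoromethanesulfonate; 19 [2,4,5-trimethoxy-3-methyl-6-(2-phenylethyl)phenyl]magnesium bromide; 22 N,N-dimethylformamide
Product: 26 2,3-dimethoxy-4-methyl-6-[2,4,5-trimethoxy-3-methyl-6-(2-phenylethyl)phenyl]benzaldehyde, via magnesiated aryl triflate 23 (not isolated), via aryne 24 (not isolated), via biarylmagnesium bromide 25 (not isolated)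
Conditions: 8 and 19 (1.3 equiv), THF, −78 °C; iPrMgCl (1.05 equiv) added slowly; −78 °C to rt; then DMF 22 (5 equiv), 0 °C to rt; 1 M HCl
Reagents that add atoms: N,N-dimethylformamide (22), CN(C)C=O (formyl carbon and oxygen); isopropylmagnesium chloride, CC(C)[Mg]Cl (magnesium and chlorine of 23 only)
Why: iPrMgCl exchanges the C6 iodine of 8 far faster than the hindered reagent 19 can, and the magnesiated triflate 23 expels MgCl(OTf) across C5/C6 already at low temperature, so that aryne 24 (C5≡C6) forms in the presence of 19. Reagent 19 carbomagnesiates the strained triple bond, which forms the C5–C5' bond and leaves magnesium on C6 (25), and 25 attacks the carbonyl carbon of DMF 22, so that acidic work-up releases the C6 formyl group and with it the C6–Cα bond. The closest known reaction type is the addition of 2,6-disubstituted arylmagnesium halides to arynes followed by an electrophilic quench, the usual entry to hindered 2-functionalised biaryls such as dialkylbiarylphosphines. The selectivity needed is the orientation of addition: the C1 methoxy group next to C6 distorts and polarises the aryne so that the nucleophile attacks the remote carbon C5 and carbanion character develops at C6 beside the electron-withdrawing C1–O bond, and C5 is also the more open end because C4 carries only hydrogen. No ring is closed and no stereocentre is set; the new axis has three ortho substituents at this stage (C6 formyl, C4' methoxy, C6' chain) and forms as a racemate. Slow addition of iPrMgCl keeps 23 and free iPrMgCl scarce, which should hold back their own addition to 24.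

**Step 15**
Reactants: 26 2,3-dimethoxy-4-methyl-6-[2,4,5-trimethoxy-3-methyl-6-(2-phenylethyl)phenyl]benzaldehyde
Product: 27 2-hydroxy-3-methoxy-4-methyl-6-[2,4,5-trimethoxy-3-methyl-6-(2-phenylethyl)phenyl]benzaldehyde
Conditions: BCl3 (1.2 equiv), CH2Cl2, −78 to −10 °C; H2O
Reagents that add atoms: none
Why: In this chelation-controlled ether cleavage boron binds the formyl oxygen and the neighbouring C1 methoxy oxygen in a six-membered chelate, so only that methyl group is lost as MeCl, and the C1 phenol later allows a phenol-specific oxidant to reach C4 without touching ring B or the anisole ring.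

**Step 16**
Reactants: 27 2-hydroxy-3-methoxy-4-methyl-6-[2,4,5-trimethoxy-3-methyl-6-(2-phenylethyl)phenyl]benzaldehyde; 21 (2-methoxybenzyl)triphenylphosphonium chloride
Product: 29 2-methoxy-6-[2-(2-methoxyphenyl)ethenyl]-3-methyl-5-[2,4,5-trimethoxy-3-methyl-6-(2-phenylethyl)phenyl]phenol (E/Z mixture), via 2-methoxybenzylidene ylide 28 (not isolated)
Conditions: 21 (2.5 equiv), KOtBu (3.5 equiv), THF, 0 °C; then 27, rt to 60 °C; aq NH4Cl
Reagents that add atoms: none
Why: Wittig olefination of salicylaldehydes with benzylic ylides is known to proceed on the phenoxide when base and ylide are used in excess, and the geometry of the Cα=Cβ bond is irrelevant.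

**Step 17**
Reactants: 29 2-methoxy-6-[2-(2-methoxyphenyl)ethenyl]-3-methyl-5-[2,4,5-trimethoxy-3-methyl-6-(2-phenylethyl)phenyl]phenol
Product: 30 2-methoxy-6-[2-(2-methoxyphenyl)ethyl]-3-methyl-5-[2,4,5-trimethoxy-3-methyl-6-(2-phenylethyl)phenyl]phenol
Conditions: H2 (1–4 bar), 10% Pd/C, EtOAc–MeOH, rt
Reagents that add atoms: none
Why: Catalytic hydrogenation saturates the only reducible group, the stilbene double bond, and completes the 2-methoxyphenethyl chain on C6.

**Step 18**
Reactants: 30 2-methoxy-6-[2-(2-methoxyphenyl)ethyl]-3-methyl-5-[2,4,5-trimethoxy-3-methyl-6-(2-phenylethyl)phenyl]phenol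
Product: 31 2-methoxy-6-[2-(2-methoxyphenyl)ethyl]-3-methyl-5-[2,4,5-trimethoxy-3-methyl-6-(2-phenylethyl)phenyl]-1,4-benzoquinone
Conditions: (KSO3)2NO (2.5 equiv), KH2PO4 buffer, acetone–H2O, rt
Reagents that add atoms: potassium nitrosodisulfonate, [K+].[K+].[O]N(S(=O)(=O)[O-])S(=O)(=O)[O-]
Why: In the Teuber oxidation the nitroxyl radical abstracts the phenolic hydrogen and a second one couples at the para carbon C4, the only unsubstituted position of ring A, so the para-quinone forms while the aryl ethers of ring B and of the side chain, which have no O–H, are not attacked.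

**Step 19**
Reactants: 31 2-methoxy-6-[2-(2-methoxyphenyl)ethyl]-3-methyl-5-[2,4,5-trimethoxy-3-methyl-6-(2-phenylethyl)phenyl]-1,4-benzoquinone
Product: 32 2-methoxy-5-[4-methoxy-5-methyl-3,6-dioxo-2-(2-phenylethyl)cyclohexa-1,4-dien-1-yl]-6-[2-(2-methoxyphenyl)ethyl]-3-methyl-1,4-benzoquinone
Conditions: (NH4)2Ce(NO3)6 (2.5 equiv), MeCN–H2O, 0 °C
Reagents that add atoms: water, O
Why: In this oxidative demethylation tetravalent cerium removes electrons from the most electron-rich arene, ring B, and water attacks C1' and C4' with loss of methanol to give the para-quinone, while the ring A quinone is inert and the monomethoxy arene has a much higher oxidation potential.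

**Step 20**
Reactants: 32 2-methoxy-5-[4-methoxy-5-methyl-3,6-dioxo-2-(2-phenylethyl)cyclohexa-1,4-dien-1-yl]-6-[2-(2-methoxyphenyl)ethyl]-3-methyl-1,4-benzoquinone
Product: 33 2-hydroxy-5-[4-hydroxy-5-methyl-3,6-dioxo-2-(2-phenylethyl)cyclohexa-1,4-dien-1-yl]-6-[2-(2-methoxyphenyl)ethyl]-3-methyl-1,4-benzoquinone (CNP0202346.0)
Conditions: 2 M aq NaOH, MeOH–THF, rt, argon; then 1 M HCl
Reagents that add atoms: sodium hydroxide, [Na+].[OH-]
Why: The C2 and C2' methoxy groups are vinylogous methyl esters, so hydroxide adds there and expels methoxide (addition–elimination); all other quinone positions carry carbon so conjugate addition cannot compete, the hydroxyquinone anions resist further attack, and the side-chain aryl methyl ether is inert to base.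

**Compound list**
1 | 2,3-dimethoxytoluene | COc1cccc(C)c1OC | starting material
2 | 2-(3,4-dimethoxy-5-methylphenyl)-4,4,5,5-tetramethyl-1,3,2-dioxaborolane | COc1cc(B2OC(C)(C)C(C)(C)O2)cc(C)c1OC | intermediate
3 | 3,4-dimethoxy-5-methylphenol | COc1cc(O)cc(C)c1OC | intermediate
4 | 1,2-dimethoxy-5-(methoxymethoxy)-3-methylbenzene | COCOc1cc(C)c(OC)c(OC)c1 | intermediate
5 | [2,3-dimethoxy-6-(methoxymethoxy)-4-methylphenyl]lithium | COCOc1cc(C)c(OC)c(OC)c1[Li] | intermediate
6 | 2-iodo-3,4-dimethoxy-1-(methoxymethoxy)-5-methylbenzene | COCOc1cc(C)c(OC)c(OC)c1I | intermediate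
7 | 2-iodo-3,4-dimethoxy-5-methylphenol | COc1c(OC)c(C)cc(O)c1I | intermediate
8 | 2-iodo-3,4-dimethoxy-5-methylphenyl trifluoromethanesulfonate | COc1c(OC)c(C)cc(OS(=O)(=O)C(F)(F)F)c1I | intermediate
9 | 2,4-dimethoxy-3-methylbenzaldehyde | COc1ccc(C=O)c(OC)c1C | starting material
10 | 2,4-dimethoxy-3-methylphenyl formate | COc1ccc(OC=O)c(OC)c1C | intermediate
11 | 2,4-dimethoxy-3-methylphenol | COc1ccc(O)c(OC)c1C | intermediate
12 | 2-hydroxy-3,5-dimethoxy-4-methylbenzaldehyde | COc1cc(C=O)c(O)c(OC)c1C | intermediate
13 | 2,3,5-trimethoxy-4-methylbenzaldehyde | COc1cc(C=O)c(OC)c(OC)c1C | intermediate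
14 | benzyltriphenylphosphonium chloride | [Cl-].C(c1ccccc1)[P+](c1ccccc1)(c1ccccc1)c1ccccc1 | starting material
15 | benzylidenetriphenylphosphorane | C(c1ccccc1)=P(c1ccccc1)(c1ccccc1)c1ccccc1 | intermediate
16 | 1,3,4-trimethoxy-2-methyl-5-(2-phenylethenyl)benzene (E/Z mixture) | COc1cc(C=Cc2ccccc2)c(OC)c(OC)c1C | intermediate
17 | 1,3,4-trimethoxy-2-methyl-5-(2-phenylethyl)benzene | COc1cc(CCc2ccccc2)c(OC)c(OC)c1C | intermediate
18 | 1-bromo-2,4,5-trimethoxy-3-methyl-6-(2-phenylethyl)benzene | COc1c(C)c(OC)c(OC)c(CCc2ccccc2)c1Br | intermediate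
19 | [2,4,5-trimethoxy-3-methyl-6-(2-phenylethyl)phenyl]magnesium bromide | COc1c(C)c(OC)c(OC)c(CCc2ccccc2)c1[Mg]Br | intermediate
20 | 2-methoxybenzyl chloride | COc1ccccc1CCl | starting material
21 | (2-methoxybenzyl)triphenylphosphonium chloride | [Cl-].COc1ccccc1C[P+](c1ccccc1)(c1ccccc1)c1ccccc1 | intermediate
22 | N,N-dimethylformamide | CN(C)C=O | starting material
23 | [2,3-dimethoxy-4-methyl-6-(trifluoromethylsulfonyloxy)phenyl]magnesium chloride | COc1c(OC)c(C)cc(OS(=O)(=O)C(F)(F)F)c1[Mg]Cl | intermediate
24 | 3,4-dimethoxy-5-methylbenzyne | COC1=C(OC)C(C)=CC#C1 | intermediate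
25 | {2,3-dimethoxy-4-methyl-6-[2,4,5-trimethoxy-3-methyl-6-(2-phenylethyl)phenyl]phenyl}magnesium bromide | COc1c(OC)c(C)cc(-c2c(OC)c(C)c(OC)c(OC)c2CCc2ccccc2)c1[Mg]Br | intermediate
26 | 2,3-dimethoxy-4-methyl-6-[2,4,5-trimethoxy-3-methyl-6-(2-phenylethyl)phenyl]benzaldehyde (tri-ortho-substituted biaryl, racemic axis) | COc1c(OC)c(C)cc(-c2c(OC)c(C)c(OC)c(OC)c2CCc2ccccc2)c1C=O | intermediate
27 | 2-hydroxy-3-methoxy-4-methyl-6-[2,4,5-trimethoxy-3-methyl-6-(2-phenylethyl)phenyl]benzaldehyde | COc1c(O)c(C=O)c(-c2c(OC)c(C)c(OC)c(OC)c2CCc2ccccc2)cc1C | intermediate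
28 | (2-methoxybenzylidene)triphenylphosphorane | COc1ccccc1C=P(c1ccccc1)(c1ccccc1)c1ccccc1 | intermediate
29 | 2-methoxy-6-[2-(2-methoxyphenyl)ethenyl]-3-methyl-5-[2,4,5-trimethoxy-3-methyl-6-(2-phenylethyl)phenyl]phenol (E/Z mixture) | COc1c(O)c(C=Cc2ccccc2OC)c(-c2c(OC)c(C)c(OC)c(OC)c2CCc2ccccc2)cc1C | intermediate
30 | 2-methoxy-6-[2-(2-methoxyphenyl)ethyl]-3-methyl-5-[2,4,5-trimethoxy-3-methyl-6-(2-phenylethyl)phenyl]phenol | COc1c(O)c(CCc2ccccc2OC)c(-c2c(OC)c(C)c(OC)c(OC)c2CCc2ccccc2)cc1C | intermediate
31 | 2-methoxy-6-[2-(2-methoxyphenyl)ethyl]-3-methyl-5-[2,4,5-trimethoxy-3-methyl-6-(2-phenylethyl)phenyl]-1,4-benzoquinone | COC1=C(C)C(=O)C(c2c(OC)c(C)c(OC)c(OC)c2CCc2ccccc2)=C(CCc2ccccc2OC)C1=O | intermediate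
32 | 2-methoxy-5-[4-methoxy-5-methyl-3,6-dioxo-2-(2-phenylethyl)cyclohexa-1,4-dien-1-yl]-6-[2-(2-methoxyphenyl)ethyl]-3-methyl-1,4-benzoquinone | COC1=C(C)C(=O)C(C2=C(CCc3ccccc3)C(=O)C(OC)=C(C)C2=O)=C(CCc2ccccc2OC)C1=O | intermediate
33 | 2-hydroxy-5-[4-hydroxy-5-methyl-3,6-dioxo-2-(2-phenylethyl)cyclohexa-1,4-dien-1-yl]-6-[2-(2-methoxyphenyl)ethyl]-3-methyl-1,4-benzoquinone (CNP0202346.0) | COc1ccccc1CCC1=C(C2=C(CCc3ccccc3)C(=O)C(O)=C(C)C2=O)C(=O)C(C)=C(O)C1=O | target

**Step count**
Total step count: 20.
Longest linear sequence: 14 steps (from 9 to 33: steps 6–12 and 14–20).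

**Steps most likely to fail**

Step 14.
- What may go wrong: carbomagnesiation by the 2,6-disubstituted reagent may be outrun by addition of 23 or of iPrMgCl to the aryne. Iodine–magnesium exchange between 19 and 8 may also compete, and the congested C6–Mg bond may be trapped only partly by DMF and be protonated on work-up.
- Fallback: the aryne is given up, and the C5–C5' bond is made by a Negishi cross-coupling after the C6 formyl group is already in place. It sets out from MOM ether 4 and Grignard reagent 19.
- Lithiation of 4 as in step 3 (aryllithium 5) and a quench with DMF 22 instead of I2 should give 2,3-dimethoxy-6-(methoxymethoxy)-4-methylbenzaldehyde F1.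
- HCl in MeOH should free 6-hydroxy-2,3-dimethoxy-4-methylbenzaldehyde F2, and Tf2O/pyridine should convert it into 2-formyl-3,4-dimethoxy-5-methylphenyl trifluoromethanesulfonate F3.
- Transmetalation of 19 with ZnCl2 gives [2,4,5-trimethoxy-3-methyl-6-(2-phenylethyl)phenyl]zinc chloride F4, which tolerates the aldehyde.
- Coupling of F3 with F4 (Pd2(dba)3, RuPhos, THF, 70 °C) comes back to the route at aldehyde 26.
- The ortho-formyl group speeds up oxidative addition of zerovalent palladium into the C5–OTf bond, and bulky dialkylbiarylphosphine ligands are established for tri-ortho-substituted biaryls.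

Step 16.
- What may go wrong: deprotonation of the C1 phenol lowers the electrophilicity of a formyl group that is flanked on both sides, so the olefination may stall.
- Fallback: the olefination is replaced by carbonyl addition and ionic deoxygenation. It sets out from aldehyde 27 and benzyl chloride 20.
- Compound 20 is converted with Mg (Et2O–THF, 0 °C, dilute, to limit Wurtz coupling) into (2-methoxybenzyl)magnesium chloride F5.
- An excess of this reagent (one equivalent is spent on the phenol) should add to the magnesium-chelated aldehyde. The product is 6-[1-hydroxy-2-(2-methoxyphenyl)ethyl]-2-methoxy-3-methyl-5-[2,4,5-trimethoxy-3-methyl-6-(2-phenylethyl)phenyl]phenol F6, a racemic carbinol whose configuration is of no consequence.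
- Et3SiH/CF3CO2H in CH2Cl2 should ionise the carbinol to the ortho-quinone methide or benzylic cation and reduce it, which comes back to the route at phenol 30.
- Material that loses a proton instead becomes stilbene 29 and is carried through step 17.

Step 18.
- What may go wrong: radical coupling at C4, which lies between the C3 methyl group and ring B, may be slow. The lipophilic phenol may also dissolve poorly in the aqueous medium, so unproductive decay of the phenoxyl radical can compete.
- Fallback: a homogeneous two-electron oxidation with a trivalent iodine reagent, setting out from phenol 30.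
- PhI(OAc)2 (2.2 equiv) in MeOH at 0 °C should methoxylate C4 twice through phenoxenium-type intermediates. The product is the quinone monoketal 2,4,4-trimethoxy-6-[2-(2-methoxyphenyl)ethyl]-3-methyl-5-[2,4,5-trimethoxy-3-methyl-6-(2-phenylethyl)phenyl]cyclohexa-2,5-dien-1-one F7, and the aryl ethers of ring B are not oxidised by this reagent in methanol.
- Dilute HCl in THF–H2O hydrolyses the ketal and comes back to the route at quinone 31.

**Further compounds**
F1 | step 14 | 2,3-dimethoxy-6-(methoxymethoxy)-4-methylbenzaldehyde | COCOc1cc(C)c(OC)c(OC)c1C=O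
F2 | step 14 | 6-hydroxy-2,3-dimethoxy-4-methylbenzaldehyde | COc1c(OC)c(C)cc(O)c1C=O
F3 | step 14 | 2-formyl-3,4-dimethoxy-5-methylphenyl trifluoromethanesulfonate | COc1c(OC)c(C)cc(OS(=O)(=O)C(F)(F)F)c1C=O
F4 | step 14 | [2,4,5-trimethoxy-3-methyl-6-(2-phenylethyl)phenyl]zinc chloride | COc1c(C)c(OC)c(OC)c(CCc2ccccc2)c1[Zn]Cl
F5 | step 16 | (2-methoxybenzyl)magnesium chloride | COc1ccccc1C[Mg]Cl
F6 | step 16 | 6-[1-hydroxy-2-(2-methoxyphenyl)ethyl]-2-methoxy-3-methyl-5-[2,4,5-trimethoxy-3-methyl-6-(2-phenylethyl)phenyl]phenol (racemic) | COc1c(O)c(C(O)Cc2ccccc2OC)c(-c2c(OC)c(C)c(OC)c(OC)c2CCc2ccccc2)cc1C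
F7 | step 18 | 2,4,4-trimethoxy-6-[2-(2-methoxyphenyl)ethyl]-3-methyl-5-[2,4,5-trimethoxy-3-methyl-6-(2-phenylethyl)phenyl]cyclohexa-2,5-dien-1-one | COC1=C(C)C(OC)(OC)C(c2c(OC)c(C)c(OC)c(OC)c2CCc2ccccc2)=C(CCc2ccccc2OC)C1=O
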